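## Retrosynthetic overview

1. Sanggenone H (15) comes from global desilylation of the tris-silyl (2S)-flavanone 14.
2. The chromanone C-ring (O1–C2 bond, the only stereocentre) is formed last, by a cinchona-thiourea-catalysed intramolecular oxa-Michael addition of a phenol onto an alkylidene β-ketoester, then loss of the tert-butyl ester and CO2.
3. The alkylidene 12 comes from a Knoevenagel condensation of the A-ring β-ketoester 11 with the B-ring chromene aldehyde 6.
4. The 2H-chromene ring is formed first, by propargyl Claisen rearrangement/oxa-6π closure of the 2-O-(1,1-dimethylpropargyl) ether of 4-O-TIPS-2,4-dihydroxybenzaldehyde.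
5. Ketoester 11 comes from 2',4',6'-trihydroxyacetophenone by bis-silylation and C-carboxylation.

Assumption: the quinidine-derived thiourea is taken to give the (2S) series. This is from memory of how this catalyst class behaves, not a verified fact for this substrate; if CD on 14 shows the opposite sense, the quinine-derived pseudo-enantiomer is used in the same step.

## Route

**Step 1**
Reactants: 1, 2,4-dihydroxybenzaldehyde; 2, triisopropylsilyl chloride
Product: 3, 2-hydroxy-4-[(triisopropylsilyl)oxy]benzaldehyde
Conditions: TIPSCl (1.05 eq), imidazole, CH2Cl2, 0 °C → rt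
Reagents that add atoms: TIPSCl, CC(C)[Si](Cl)(C(C)C)C(C)C
Why: Selective silylation of the more acidic, non-hydrogen-bonded 4-OH; the 2-OH is chelated to the aldehyde and hindered.

**Step 2**
Reactants: 3; 4, 3-chloro-3-methylbut-1-yne
Product: 5, 2-[(2-methylbut-3-yn-2-yl)oxy]-4-[(triisopropylsilyl)oxy]benzaldehyde
Conditions: 4 (1.5 eq), DBU, CuCl2·2H2O (1 mol%), MeCN, 0 °C → rt
Reagents that add atoms: 3-chloro-3-methylbut-1-yne, C#CC(C)(C)Cl
Why: Copper-catalysed propargylic O-alkylation of an acidic phenol with a tertiary propargyl chloride; the TIPS ether and aldehyde tolerate DBU.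

**Step 3**
Reactants: 5
Product: 6, 2,2-dimethyl-5-[(triisopropylsilyl)oxy]-2H-chromene-8-carbaldehyde
Conditions: o-xylene, BHT (cat.), 140–150 °C, N2
Reagents that add atoms: none
Why: Aromatic propargyl Claisen rearrangement to C3 (the only free ortho position), then 1,5-H shift and oxa-6π electrocyclisation, gives the chromene fused on the oxygen ortho to the CHO.

**Step 4**
Reactants: 7, 2',4',6'-trihydroxyacetophenone (dried monohydrate); 8, tert-butyldimethylsilyl chloride
Product: 9, 1-{2,4-bis[(tert-butyldimethylsilyl)oxy]-6-hydroxyphenyl}ethan-1-one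
Conditions: TBSCl (2.2 eq), i-Pr2NEt, DMF, 0 °C → rt
Reagents that add atoms: TBSCl, CC(C)(C)[Si](C)(C)Cl
Why: Phenol silylation stops at the bis-ether because the last ortho-OH is strongly hydrogen-bonded to the ketone.

**Step 5**
Reactants: 9; 10, di-tert-butyl dicarbonate
Product: 11, tert-butyl 3-{2,4-bis[(tert-butyldimethylsilyl)oxy]-6-hydroxyphenyl}-3-oxopropanoate
Conditions: LiHMDS (3.3 eq), THF, −78 °C; Boc2O (1.1 eq), −78 → −20 °C; cold AcOH quench
Reagents that add atoms: Boc2O, CC(C)(C)OC(=O)OC(=O)OC(C)(C)C
Why: Crossed-Claisen-type C-acylation of the phenoxide/enolate dianion, which reacts at carbon; the third equivalent of base takes up the acidic product.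

**Step 6**
Reactants: 11; 6
Product: 12, tert-butyl 2-{2,4-bis[(tert-butyldimethylsilyl)oxy]-6-hydroxybenzoyl}-3-{2,2-dimethyl-5-[(triisopropylsilyl)oxy]-2H-chromen-8-yl}prop-2-enoate (alkene geometry not assigned; purified from any cyclised material)
Conditions: piperidine (20 mol%), AcOH (20 mol%), 4 Å MS, PhMe, rt → 40 °C
Reagents that add atoms: none (both partners are numbered reactants)
Why: Knoevenagel condensation under buffered amine catalysis; the bulky tert-butyl ester and mild conditions suppress premature racemic ring closure.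

**Step 7**
Reactants: 12
Product: 14, (2S)-5,7-bis[(tert-butyldimethylsilyl)oxy]-2-{2,2-dimethyl-5-[(triisopropylsilyl)oxy]-2H-chromen-8-yl}-2,3-dihydro-4H-chromen-4-one, via non-isolated 13, the corresponding tert-butyl (2S)-4-oxochromane-3-carboxylate
Conditions: N-[3,5-bis(trifluoromethyl)phenyl]-N'-[(9R)-6'-methoxycinchonan-9-yl]thiourea (quinidine-derived, 10 mol%), PhMe, −25 °C; then TsOH·H2O (0.5–1 eq), 80 °C
Reagents that add atoms: none
Why: Enantioselective intramolecular oxa-Michael addition in which the thiourea binds the β-ketoester and the quinuclidine delivers the phenol to one alkene face, setting C2 as S; TsOH then protonates the amine (blocking retro-Michael) and cleaves/decarboxylates the tert-butyl ester. Any partly desilylated material converges in step 8.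

**Step 8**
Reactants: 14
Product: 15, Sanggenone H, (2S)-5,7-dihydroxy-2-(5-hydroxy-2,2-dimethyl-2H-chromen-8-yl)-2,3-dihydro-4H-chromen-4-one
Conditions: TBAF/AcOH (1:1, 4 eq), THF, 0 °C; pH 6 buffer work-up
Reagents that add atoms: none
Why: Fluoride desilylation of the three aryl silyl ethers; acetic acid buffering keeps phenoxide concentration low so the base-labile C2 centre is not scrambled by retro-oxa-Michael opening, and the chromene is untouched.

## Compound list

1 | 2,4-dihydroxybenzaldehyde | O=Cc1ccc(O)cc1O | starting material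
2 | triisopropylsilyl chloride | CC(C)[Si](Cl)(C(C)C)C(C)C | starting material
3 | 2-hydroxy-4-[(triisopropylsilyl)oxy]benzaldehyde | O=Cc1ccc(O[Si](C(C)C)(C(C)C)C(C)C)cc1O | intermediate
4 | 3-chloro-3-methylbut-1-yne | C#CC(C)(C)Cl | starting material
5 | 2-[(2-methylbut-3-yn-2-yl)oxy]-4-[(triisopropylsilyl)oxy]benzaldehyde | O=Cc1ccc(O[Si](C(C)C)(C(C)C)C(C)C)cc1OC(C)(C)C#C | intermediate
6 | 2,2-dimethyl-5-[(triisopropylsilyl)oxy]-2H-chromene-8-carbaldehyde | CC1(C)C=Cc2c(O[Si](C(C)C)(C(C)C)C(C)C)ccc(C=O)c2O1 | intermediate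
7 | 2',4',6'-trihydroxyacetophenone | CC(=O)c1c(O)cc(O)cc1O | starting material
8 | tert-butyldimethylsilyl chloride | CC(C)(C)[Si](C)(C)Cl | starting material
9 | 1-{2,4-bis[(tert-butyldimethylsilyl)oxy]-6-hydroxyphenyl}ethan-1-one | CC(=O)c1c(O)cc(O[Si](C)(C)C(C)(C)C)cc1O[Si](C)(C)C(C)(C)C | intermediate
10 | di-tert-butyl dicarbonate | CC(C)(C)OC(=O)OC(=O)OC(C)(C)C | starting material
11 | tert-butyl 3-{2,4-bis[(tert-butyldimethylsilyl)oxy]-6-hydroxyphenyl}-3-oxopropanoate | CC(C)(C)OC(=O)CC(=O)c1c(O)cc(O[Si](C)(C)C(C)(C)C)cc1O[Si](C)(C)C(C)(C)C | intermediate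
12 | alkylidene β-ketoester (geometry unassigned) | CC(C)(C)OC(=O)C(=Cc1ccc(O[Si](C(C)C)(C(C)C)C(C)C)c2C=CC(C)(C)Oc12)C(=O)c1c(O)cc(O[Si](C)(C)C(C)(C)C)cc1O[Si](C)(C)C(C)(C)C | intermediate
13 | tert-butyl (2S)-5,7-bis(TBSO)-2-[2,2-dimethyl-5-(TIPSO)-2H-chromen-8-yl]-4-oxochromane-3-carboxylate (C3 unassigned, not isolated) | CC1(C)C=Cc2c(O[Si](C(C)C)(C(C)C)C(C)C)ccc([C@@H]3C(C(=O)OC(C)(C)C)C(=O)c4c(O[Si](C)(C)C(C)(C)C)cc(O[Si](C)(C)C(C)(C)C)cc4O3)c2O1 | intermediate
14 | (2S)-5,7-bis(TBSO)-2-[2,2-dimethyl-5-(TIPSO)-2H-chromen-8-yl]chroman-4-one | CC1(C)C=Cc2c(O[Si](C(C)C)(C(C)C)C(C)C)ccc([C@@H]3CC(=O)c4c(O[Si](C)(C)C(C)(C)C)cc(O[Si](C)(C)C(C)(C)C)cc4O3)c2O1 | intermediate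
15 | Sanggenone H | CC1(C)C=Cc2c(O)ccc([C@@H]3CC(=O)c4c(O)cc(O)cc4O3)c2O1 | target

## Summary

Total steps: 8 (step 7 is a one-pot, two-stage operation).
Longest linear sequence: 6 (steps 1, 2, 3, 6, 7, 8); the A-ring branch (steps 4, 5) joins at step 6.

Steps most likely to fail:

1. **Step 7.** The ortho-alkoxy aryl group and the 5-silyloxy group may lower the ee or reverse its sense, and the electron-rich B-ring may allow partial acid racemisation at 80 °C. Fallback: set C2 by asymmetric conjugate arylation instead. Convert 9 to 5,7-bis(silyloxy)chromone (DMF-DMA, then cyclisation) and add the 8-chromenylboronic acid under Rh(I)/chiral diene or Pd(II)/(R)-t-BuPyOx catalysis. The boronic acid would come from 4-bromoresorcinol by the same silylation/propargylation/Claisen sequence, then Li–Br exchange and borylation.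

2. **Step 6.** The aldehyde is hindered and electron-rich, so condensation may be sluggish, and premature racemic oxa-Michael closure would erode ee. Fallback: replace the Knoevenagel with a Mannich/elimination sequence. Convert 6 to its N-tosyl imine (TsNH2, Ti(OEt)4), add 11 under mild base, and eliminate TsNH2 to reach the same alkylidene 12.

3. **Step 5.** The dianion may undergo O-Boc formation, silyl migration, or closure to a 4-hydroxycoumarin instead of clean C-carboxylation. Fallback: build the ketoester from the ester oxidation level. Bis-silylate methyl 2,4,6-trihydroxybenzoate and run a crossed Claisen condensation with excess lithium tert-butyl acetate (LDA, t-BuOAc, THF, −78 °C → 0 °C) to give 11.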